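**Strategy.** The eudesmane ring B (C5–C10) carries one exocyclic carbon, C11, on C7, flanked by the C6 and C8 methylenes. This lets C11 start life inside the ring. A trans-fused bicyclo[5.4.0]undecenone (ring A six-membered, ring B seven-membered with a C7=C11 olefin) is made by asymmetric conjugate addition, enolate allylation and ring-closing metathesis. A thallium trinitrate oxidative rearrangement then contracts the cycloheptene to the cyclohexane and ejects C11 as the formyl group on C7. Oxidation to the ester, methylenation and radical hydration at C4, Williamson coupling with the allylic bromide from isocupressic acid and methyl Grignard addition complete the target.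

Key step: step 3

Remark: natural (+)-isocupressic acid (14) is assumed purchasable as the enantiomer shown; the sesquiterpene half uses eudesmane numbering and the diterpene half labdane numbering; C5, α to the C4 ketone, is labile from 5 to 10 and is drawn as the trans isomer that step 5 selects.

**Step 1**
Reactants: 1 3-methylcyclohex-2-en-1-one; 2 but-3-en-1-ylmagnesium bromide; 3 allyl iodide
Product: 5 (2R,3R)-3-(but-3-en-1-yl)-3-methyl-2-(prop-2-en-1-yl)cyclohexan-1-one, via bromomagnesium enolate 4 (not isolated)
Conditions: Cu(OTf)2 (3 mol%), chiral imidazolinium salt (carbene ligand precursor, 4 mol%, enantiomer giving the 3R centre), Et2O, 0 °C; then 3, DMPU, 0 °C → rt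
Reagents that add atoms: none
Why: Copper-catalysed asymmetric conjugate addition of the Grignard reagent, in which the chiral carbene–copper complex selects the enone face and sets the quaternary C10 (3R), followed by C-allylation of the regiospecific magnesium enolate; the 2,3-trans isomer should form together with its C2 epimer, which is carried along because C5 is re-set in step 5.

**Step 2**
Reactants: 5 (2R,3R)-3-(but-3-en-1-yl)-3-methyl-2-(prop-2-en-1-yl)cyclohexan-1-one
Product: 6 (4aR,9aR)-4a-methyl-2,3,4,4a,5,6,9,9a-octahydro-1H-benzo[7]annulen-1-one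
Conditions: second-generation Grubbs catalyst RuCl2(=CHPh)(PCy3)(H2IMes) (3 mol%), CH2Cl2 (0.01 M), 40 °C
Reagents that add atoms: none
Why: Ring-closing metathesis of the allyl and butenyl termini closes the seven-membered ring with loss of ethene, the ring enforces the cis olefin, and no stereocentre is touched.

**Step 3**
Reactants: 6 (4aR,9aR)-4a-methyl-2,3,4,4a,5,6,9,9a-octahydro-1H-benzo[7]annulen-1-one
Product: 8 (2R,4aR,8aR)-4a-methyl-8-oxodecahydronaphthalene-2-carbaldehyde, via dimethyl acetal 7 (not isolated)
Conditions: Tl(NO3)3·3H2O (1.05 equiv), MeOH, 0 °C; then 2 M aq. HCl, THF, rt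
Reagents that add atoms: methanol, CO (the two methoxy groups of 7); water, O (the formyl oxygen of 8)
Why: Electrophilic trivalent thallium adds to the C7=C11 olefin with anti attack of methanol, and heterolysis of the weak C–Tl bond is coupled to an antiperiplanar 1,2-shift of the neighbouring ring carbon (C8 from C11 to C7, or C6 from C7 to C11), giving an exocyclic oxocarbenium ion that methanol traps as acetal 7 and aqueous acid converts into aldehyde 8. The closest known reaction type is the thallium trinitrate oxidative rearrangement of cycloalkenes to ring-contracted cycloalkanecarbaldehyde acetals. Ring B is closed not by an exo or endo cyclisation but by this 1,2-alkyl shift, which shrinks the seven-membered ring to the six-membered one. The only new stereocentre, C7, is formed with inversion at the thallated carbon and is then under thermodynamic control, the formyl group (and after step 4 the ester) equilibrating through its enol to the equatorial 7β position. The constitution is secured because the olefin sits symmetrically between the C6 and C8 methylenes, so either regiochemistry of methoxythallation leaves the extruded carbon on the same ring atom. Chemoselectivity over the enolisable C4 ketone rests on the much faster oxythallation of the olefin at 0 °C with one equivalent of oxidant.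

**Step 4**
Reactants: 8 (2R,4aR,8aR)-4a-methyl-8-oxodecahydronaphthalene-2-carbaldehyde
Product: 10 methyl (2R,4aR,8aR)-4a-methyl-8-oxodecahydronaphthalene-2-carboxylate, via keto acid 9 (not isolated)
Conditions: NaClO2, NaH2PO4, 2-methylbut-2-ene, tBuOH/H2O, rt; then TMSCHN2, MeOH/PhMe, 0 °C; then NaOMe (cat.), MeOH, 50 °C
Reagents that add atoms: sodium chlorite, [Na+].[O-]Cl=O; trimethylsilyldiazomethane, C[Si](C)(C)C=[N+]=[N-]
Why: Pinnick oxidation touches only the aldehyde, diazomethane-type esterification gives the methyl ester, and methoxide equilibration through the ester enolate should leave the ester equatorial (7β) on chair ring B, which is the element that controls C7.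

**Step 5**
Reactants: 10 methyl (2R,4aR,8aR)-4a-methyl-8-oxodecahydronaphthalene-2-carboxylate
Product: 11 methyl (2R,4aR,8aS)-4a-methyl-8-methylidenedecahydronaphthalene-2-carboxylate
Conditions: Ph3PCH3Br, KOtBu, THF, rt → 50 °C
Reagents that add atoms: methyltriphenylphosphonium bromide, C[P+](c1ccccc1)(c1ccccc1)c1ccccc1.[Br-]
Why: Wittig methylenation under conditions where the C5 epimers interconvert through the ketone enolate; the trans-fused ketone, open on its equatorial α face, should be consumed faster than the cis-fused one shielded by ring B (Curtin–Hammett), and C5 is fixed once C4 is no longer a carbonyl.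

**Step 6**
Reactants: 11 methyl (2R,4aR,8aS)-4a-methyl-8-methylidenedecahydronaphthalene-2-carboxylate
Product: 13 methyl (2R,4aR,8R,8aR)-8-hydroxy-4a,8-dimethyldecahydronaphthalene-2-carboxylate, via tertiary hydroperoxide 12 (not isolated)
Conditions: Mn(dpm)3 (5 mol%), PhSiH3, O2 (1 atm), iPrOH/CH2Cl2, 0 °C → rt; then PPh3
Reagents that add atoms: dioxygen, O=O
Why: Mukaiyama hydration: hydrogen atom transfer from a manganese hydride to the CH2 terminus gives the tertiary C4 radical, O2 is captured on the α face anti to the axial C10 methyl, and PPh3 reduces the hydroperoxide, so the equatorial 4α-OH with axial 4β-methyl should result while the ester is untouched.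

**Step 7**
Reactants: 14 (+)-isocupressic acid
Product: 15 prop-2-en-1-yl (1S,4aR,5S,8aR)-5-[(3E)-5-hydroxy-3-methylpent-3-en-1-yl]-1,4a-dimethyl-6-methylidenedecahydronaphthalene-1-carboxylate
Conditions: allyl bromide, K2CO3, DMF, rt
Reagents that add atoms: allyl bromide, C=CCBr
Why: SN2 O-alkylation of the carboxylate works even for the hindered axial C19 acid because the reaction occurs at the allyl carbon, and the primary allylic alcohol is not deprotonated by carbonate.

**Step 8**
Reactants: 15 prop-2-en-1-yl (1S,4aR,5S,8aR)-5-[(3E)-5-hydroxy-3-methylpent-3-en-1-yl]-1,4a-dimethyl-6-methylidenedecahydronaphthalene-1-carboxylate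
Product: 16 prop-2-en-1-yl (1S,4aR,5S,8aR)-5-[(3E)-5-bromo-3-methylpent-3-en-1-yl]-1,4a-dimethyl-6-methylidenedecahydronaphthalene-1-carboxylate
Conditions: CBr4, PPh3, CH2Cl2, 0 °C
Reagents that add atoms: tetrabromomethane, BrC(Br)(Br)Br
Why: Appel bromination of the primary allylic alcohol proceeds by SN2 at C15 with retention of the E olefin and without touching the exocyclic methylene or the ester.

**Step 9**
Reactants: 13 methyl (2R,4aR,8R,8aR)-8-hydroxy-4a,8-dimethyldecahydronaphthalene-2-carboxylate; 16 allyl ester bromide from step 8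
Product: 18 prop-2-en-1-yl (1S,4aR,5S,8aR)-5-[(3E)-5-{[(1R,4aR,7R,8aR)-7-(methoxycarbonyl)-1,4a-dimethyldecahydronaphthalen-1-yl]oxy}-3-methylpent-3-en-1-yl]-1,4a-dimethyl-6-methylidenedecahydronaphthalene-1-carboxylate, via potassium alkoxide 17 (not isolated)
Conditions: KH, THF, 0 °C; then 16, 18-crown-6 (cat.), THF, 0 °C → rt
Reagents that add atoms: none
Why: Williamson ether synthesis: the tertiary potassium alkoxide displaces the primary allylic bromide by SN2, the C4–O bond is never broken so C4 keeps its configuration, and the α-branched C7 ester and the neopentyl allyl ester are slow to enolise or transesterify.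

**Step 10**
Reactants: 18 allyl ester ether from step 9
Product: 19 (1S,4aR,5S,8aR)-5-[(3E)-5-{[(1R,4aR,7R,8aR)-7-(methoxycarbonyl)-1,4a-dimethyldecahydronaphthalen-1-yl]oxy}-3-methylpent-3-en-1-yl]-1,4a-dimethyl-6-methylidenedecahydronaphthalene-1-carboxylic acid
Conditions: Pd(PPh3)4 (5 mol%), morpholine, THF, rt
Reagents that add atoms: none
Why: Tsuji–Trost deallylation: zerovalent palladium ionises the allyl carboxylate and morpholine traps the allyl unit, whereas the alkyl allyl ether (alkoxide is a poor leaving group) and the methyl ester are inert.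

**Step 11**
Reactants: 19 acid methyl ester from step 10
Product: 21 target, (1S,4aR,5S,8aR)-5-[(3E)-5-{[(1R,4aR,7R,8aR)-7-(2-hydroxypropan-2-yl)-1,4a-dimethyldecahydronaphthalen-1-yl]oxy}-3-methylpent-3-en-1-yl]-1,4a-dimethyl-6-methylidenedecahydronaphthalene-1-carboxylic acid, via methyl ketone 20 (not isolated)
Conditions: MeMgBr (6 equiv), THF, 0 °C → rt; aq. NH4Cl
Reagents that add atoms: methylmagnesium bromide, C[Mg]Br
Why: Double Grignard addition to the C7 methyl ester through the methyl ketone gives the C11 tertiary alcohol, while the C19 acid is masked in the flask as its magnesium carboxylate, which does not add the reagent; no stereocentre is touched.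

**Compound list**
1 | 3-methylcyclohex-2-en-1-one | CC1=CC(=O)CCC1 | starting material
2 | but-3-en-1-ylmagnesium bromide | C=CCC[Mg]Br | starting material
3 | allyl iodide (3-iodoprop-1-ene) | C=CCI | starting material
4 | bromomagnesium (R)-3-(but-3-en-1-yl)-3-methylcyclohex-1-en-1-olate | Br[Mg]OC1=C[C@@](C)(CCC=C)CCC1 | intermediate
5 | (2R,3R)-3-(but-3-en-1-yl)-3-methyl-2-(prop-2-en-1-yl)cyclohexan-1-one | O=C1CCC[C@](C)(CCC=C)[C@H]1CC=C | intermediate
6 | (4aR,9aR)-4a-methyl-2,3,4,4a,5,6,9,9a-octahydro-1H-benzo[7]annulen-1-one (trans-fused, 7,8-olefin) | O=C1CCC[C@]2(C)CC/C=C\C[C@H]21 | intermediate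
7 | (4aR,8aR)-7-(dimethoxymethyl)-4a-methyloctahydronaphthalen-1(2H)-one (C7 epimers) | O=C1CCC[C@]2(C)CCC(C(OC)OC)C[C@H]21 | intermediate
8 | (2R,4aR,8aR)-4a-methyl-8-oxodecahydronaphthalene-2-carbaldehyde | O=C1CCC[C@]2(C)CC[C@@H](C=O)C[C@H]21 | intermediate
9 | (2R,4aR,8aR)-4a-methyl-8-oxodecahydronaphthalene-2-carboxylic acid | O=C1CCC[C@]2(C)CC[C@@H](C(=O)O)C[C@H]21 | intermediate
10 | methyl (2R,4aR,8aR)-4a-methyl-8-oxodecahydronaphthalene-2-carboxylate | O=C1CCC[C@]2(C)CC[C@@H](C(=O)OC)C[C@H]21 | intermediate
11 | methyl (2R,4aR,8aS)-4a-methyl-8-methylidenedecahydronaphthalene-2-carboxylate | C=C1CCC[C@]2(C)CC[C@@H](C(=O)OC)C[C@H]21 | intermediate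
12 | methyl (2R,4aR,8R,8aR)-8-hydroperoxy-4a,8-dimethyldecahydronaphthalene-2-carboxylate | OO[C@]1(C)CCC[C@]2(C)CC[C@@H](C(=O)OC)C[C@H]21 | intermediate
13 | methyl (2R,4aR,8R,8aR)-8-hydroxy-4a,8-dimethyldecahydronaphthalene-2-carboxylate | O[C@]1(C)CCC[C@]2(C)CC[C@@H](C(=O)OC)C[C@H]21 | intermediate
14 | (+)-isocupressic acid, (1S,4aR,5S,8aR)-5-[(3E)-5-hydroxy-3-methylpent-3-en-1-yl]-1,4a-dimethyl-6-methylidenedecahydronaphthalene-1-carboxylic acid | C=C1CC[C@@H]2[C@](C)(CCC[C@]2(C)C(=O)O)[C@H]1CC/C(C)=C/CO | starting material
15 | allyl isocupressate (prop-2-en-1-yl ester of 14) | C=C1CC[C@@H]2[C@](C)(CCC[C@]2(C)C(=O)OCC=C)[C@H]1CC/C(C)=C/CO | intermediate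
16 | allyl (13E)-15-bromolabda-8(17),13-dien-19-oate (15-bromide of 15) | C=C1CC[C@@H]2[C@](C)(CCC[C@]2(C)C(=O)OCC=C)[C@H]1CC/C(C)=C/CBr | intermediate
17 | potassium alkoxide of 13 | [K+].[O-][C@]1(C)CCC[C@]2(C)CC[C@@H](C(=O)OC)C[C@H]21 | intermediate
18 | C4–O–C15 ether with C19 allyl ester and C7 methyl ester | C=C1CC[C@@H]2[C@](C)(CCC[C@]2(C)C(=O)OCC=C)[C@H]1CC/C(C)=C/CO[C@]1(C)CCC[C@]2(C)CC[C@@H](C(=O)OC)C[C@H]21 | intermediate
19 | C4–O–C15 ether with free C19 acid and C7 methyl ester | C=C1CC[C@@H]2[C@](C)(CCC[C@]2(C)C(=O)O)[C@H]1CC/C(C)=C/CO[C@]1(C)CCC[C@]2(C)CC[C@@H](C(=O)OC)C[C@H]21 | intermediate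
20 | C4–O–C15 ether with free C19 acid and 7β-acetyl group | C=C1CC[C@@H]2[C@](C)(CCC[C@]2(C)C(=O)O)[C@H]1CC/C(C)=C/CO[C@]1(C)CCC[C@]2(C)CC[C@@H](C(C)=O)C[C@H]21 | intermediate
21 | CNP0156875.1, (1S,4aR,5S,8aR)-5-[(3E)-5-{[(1R,4aR,7R,8aR)-7-(2-hydroxypropan-2-yl)-1,4a-dimethyldecahydronaphthalen-1-yl]oxy}-3-methylpent-3-en-1-yl]-1,4a-dimethyl-6-methylidenedecahydronaphthalene-1-carboxylic acid | C=C1CC[C@@H]2[C@](C)(CCC[C@]2(C)C(=O)O)[C@H]1CC/C(C)=C/CO[C@]1(C)CCC[C@]2(C)CC[C@@H](C(C)(C)O)C[C@H]21 | target

**Totals**
Total step count: 11. Longest linear sequence: 9 steps (steps 1–6, then 9–11); the labdane branch (steps 7 and 8) joins at step 9.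

**Steps most likely to fail**

Step 3 (key step). The thallium adduct may collapse by hydride shift to the cycloheptanone ketal or by simple 1,2-dimethoxylation instead of by ring-carbon migration, and the enolisable ketone may be over-oxidised. The fallback sets out from 6 and changes the approach to a stepwise semipinacol contraction. Epoxidation of the ring B olefin with mCPBA (NaHCO3, CH2Cl2) should give the 7,8-epoxide F1 (either face serves). LiBr with HMPA in toluene at 80 °C then opens it to the trans-bromohydrin lithium alkoxide, whose ring bond antiperiplanar to bromide migrates with loss of LiBr. Both regioisomeric bromohydrins converge on the C7 carbaldehyde, and brief acid equilibration brings the material back to the route at 8.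

Step 5. Epimerisation at C5 may be too slow, or the two ring-fusion isomers may be methylenated at similar rates, so that cis-fused olefin contaminates the product. The fallback sets out from 10. TMSCl, Et3N and DMF at 80 °C should give the thermodynamic tetrasubstituted silyl enol ether F2. Kinetic protonation (Bu4NF, AcOH, THF, −78 °C) from the α face, anti to the angular methyl, regenerates 10 as the trans-fused isomer alone. Immediate non-basic Takai–Lombardo methylenation (Zn, CH2Br2, TiCl4, THF) then gives 11, where the fallback rejoins the route.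

Step 9. The hindered, basic tertiary alkoxide may eliminate HBr from the allylic bromide to a diene, attack in SN2' fashion, or degrade the C7 ester, instead of substituting at C15. The fallback sets out from 13 and 14 and forms the C–O bond by palladium catalysis; it needs the C19 acid as a methyl ester because an allyl ester is itself ionised by zerovalent palladium. TMSCHN2 converts 14 into methyl isocupressate F3, and methyl chloroformate with pyridine gives its C15 methyl carbonate F4. Allylic etherification of F4 with the zinc alkoxide of 13 (Et2Zn 0.5 equiv, Pd(OAc)2 5 mol%, 2-(di-tert-butylphosphino)biphenyl, THF, rt) should give the linear E diester ether F5. MeMgBr at 0 °C adds only to the secondary C7 ester, the axial neopentyl C19 ester being too hindered, to give the target methyl ester F6. SN2 demethylation with lithium propane-1-thiolate in HMPA at rt then releases the acid, and the fallback comes back to the route at 21.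

**Further compounds**
F1 | step 3 | (4aR,9aR)-7,8-epoxy-4a-methyldecahydro-1H-benzo[7]annulen-1-one | O=C1CCC[C@]2(C)CCC3OC3C[C@H]21
F2 | step 5 | methyl (2R,4aR)-4a-methyl-8-[(trimethylsilyl)oxy]-1,2,3,4,4a,5,6,7-octahydronaphthalene-2-carboxylate | C[Si](C)(C)OC=1CCC[C@]2(C)CC[C@@H](C(=O)OC)CC2=1
F3 | step 9 | methyl isocupressate | C=C1CC[C@@H]2[C@](C)(CCC[C@]2(C)C(=O)OC)[C@H]1CC/C(C)=C/CO
F4 | step 9 | methyl isocupressate 15-(methyl carbonate) | C=C1CC[C@@H]2[C@](C)(CCC[C@]2(C)C(=O)OC)[C@H]1CC/C(C)=C/COC(=O)OC
F5 | step 9 | C4–O–C15 ether with C19 methyl ester and C7 methyl ester | C=C1CC[C@@H]2[C@](C)(CCC[C@]2(C)C(=O)OC)[C@H]1CC/C(C)=C/CO[C@]1(C)CCC[C@]2(C)CC[C@@H](C(=O)OC)C[C@H]21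
F6 | step 9 | methyl ester of 21 | C=C1CC[C@@H]2[C@](C)(CCC[C@]2(C)C(=O)OC)[C@H]1CC/C(C)=C/CO[C@]1(C)CCC[C@]2(C)CC[C@@H](C(C)(C)O)C[C@H]21
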